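## Analysis of the target

- The target is an 8,8''-linked biflavonoid. A (2S)-flavanone (naringenin type: benzo ring A, dihydropyranone ring C, 4-hydroxyphenyl ring B on C2) is bonded through C8 to C8'' of a flavone (apigenin type: ring A'', pyranone ring C'' with C2''=C3'', ring B'' on C2'').
- It has one sp3 stereocenter, C2 (S). The C8–C8'' axis is flanked by four ortho oxygens (O1, 7-OH, O1'', 7''-OH) and is certainly hindered, but the given structure does not define its configuration.
- C2 is labile: base opens ring C by a retro-oxa-Michael reaction (helped by the free 4'- and 5-hydroxyls), and strong acid can ionize the benzylic C2–O1 bond. It should be set late and unveiled under neutral conditions, in the presence of six phenols and the flavone enone.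
- The first difficulty is the C8–C8'' bond: a tetra-ortho-substituted biaryl between two almost identical, electron-rich rings A, each with two open sites (C6 and C8).
- The second difficulty is that the two halves differ only by two hydrogens at C2–C3, so any union of preformed halves must tell apart partners of nearly equal reactivity.
- The feature that invites the key move: without the two rings B (bonds C2–C1' and C2''–C1''') the molecule is a C2-symmetric 8,8'-bichromone. Its only hard bond, C8–C8', joins two identical rings A at the carbon that the 5,7-dioxygenation makes most nucleophilic (para to O5, ortho to O7 and O1).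
- The plan therefore dimerizes one simple chromone by direct oxidative C8–H/C8–H coupling. The same arylboronic acid then enters the two chromone rings with two outcomes: oxidative (flavone) and enantioselective (flavanone).

## Retrosynthetic reasoning

**10 to 9.** The six phenols are masked as benzyl ethers, so the last step is a neutral hydrogenolysis. No base or Lewis acid touches C2 after it is set, and benzyl ethers are electron-donating enough to keep ring A nucleophilic in the key step.

**9 to 8 and 6.** The C2–C1' bond of the flavanone is cut, which removes ring B and the only stereocenter together. Forward, a catalytic enantioselective conjugate addition of boronic acid 6 to the remaining chromone ring of 8 makes this bond and sets C2 (S) under catalyst control. The cut is placed here because the stereocenter then appears after every oxidative step. The flavone ring of 8 is a β,β-disubstituted, aryl-conjugated enone and should not compete with the unsubstituted chromone ring.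

**8 to 5 and 6.** The C2''–C1''' bond of the flavone is cut in the same way. Forward, 6 is added to one chromone ring of the symmetric dimer 5 and the adduct 7 is dehydrogenated in the same flask. This is the desymmetrizing step: the two rings of 5 are equivalent, so 6 is the limiting reagent and unreacted 5 is recycled. Both rings B thus come from one reagent, and only the fate of the palladium enolate (oxidation or protonation) distinguishes the halves.

**5 to two molecules of 4.** The C8–C8' bond is cut, which halves the molecule. Forward, an oxidative dehydrogenative homocoupling with a trivalent iodine oxidant joins two unfunctionalized C8–H positions. The dimerization is done at the chromone stage because no ring B is yet present to be oxidized or attacked, no labile stereocenter is exposed to oxidant, and only one monomer is needed. Homocoupling also removes the hetero-selectivity problem; what remains is site selectivity for C8, which the substitution pattern provides.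

**4 to 1 and 2.** Ring C is cut at O1–C2 and C2–C3. Forward, the acetophenone 1 condenses with the amide acetal 2 to the enaminone 3, which cyclizes under acid to the chromone.

## Alternatives that were turned down

**Alternative 1:** The textbook disconnection cuts C8–C8'' between preformed halves. The forward key step is a Suzuki–Miyaura coupling (zerovalent palladium, aqueous base) of the 8-iodoflavone A1 with the flavanone 8-boronate A2.
- Both partners need their own multi-step synthesis, including regioselective C8 halogenation and borylation, for about ten steps in all.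
- 2,6-Dioxygenated arylboron compounds such as A2 protodeboronate readily.
- A tetra-ortho-substituted coupling needs heat and base, under which ring C of A2 opens and C2 racemizes.

**Alternative 2:** The same bond is made without prefunctionalization by oxidative cross-dehydrogenative coupling of the intact (S)-flavanone A3 with the flavone A4.
- Rings A of A3 and A4 have nearly the same oxidation potential and nucleophilicity, so nothing favours hetero- over homo-coupling and a statistical mixture of dimers must be expected.
- Ring B of A3 is a non-conjugated 4-alkoxyphenyl group, about as oxidizable as ring A, and offers C3' as a further coupling site.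
- The labile C2 of A3 would sit through oxidant and acid.

**Alternative 3:** Hidden symmetry is used one oxidation level higher: A4 is homocoupled at C8 to the C2-symmetric biflavone A5, and C2 is then set by enantioselective conjugate reduction of one C2=C3 bond.
- Enantioselective 1,4-reduction of a 2-aryl-chromenone is far less general than aryl addition to an unsubstituted chromone, tends to run on to the C4 alcohol, and must stop after one of two identical rings.
- Hydrogen-based catalysts compete with hydrogenolysis of the benzyl ethers. That would force methyl ethers and a final Lewis-acid demethylation that endangers C2.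

Key step: step 2

**Remarks.**
- The given structure fixes only C2 (S) and leaves the C8–C8'' axis open. The route controls C2 and carries both rotamers about the axis, which are diastereomers from 9 onward and separable there if one is wanted.
- Compound 1 is taken as a catalogue compound.

## Route

Step 1
Reactants: 1 1-[2,4-bis(benzyloxy)-6-hydroxyphenyl]ethan-1-one; 2 N,N-dimethylformamide dimethyl acetal
Product: 4 5,7-bis(benzyloxy)-4H-chromen-4-one, via enaminone 3 (not isolated)
Conditions: 2 (3 equiv), toluene, 100 °C; then conc. aq. HCl, CH2Cl2, 40 °C
Reagents that add atoms: none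
Why: Condensation of the methyl ketone with the amide acetal gives the (E)-β-dimethylamino enone 3; acid then promotes conjugate addition of the ortho phenol and loss of dimethylamine, closing ring C (enaminone route to chromones), with the acetal carbon becoming C2.

Step 2
Reactants: 4 5,7-bis(benzyloxy)-4H-chromen-4-one (two molecules)
Product: 5 5,5',7,7'-tetrakis(benzyloxy)-4H,4'H-[8,8'-bichromene]-4,4'-dione
Conditions: PhI(OCOCF3)2 (0.55 equiv), (CF3)2CHOH–CH2Cl2, −20 °C to rt
Reagents that add atoms: none
Why: PhI(OCOCF3)2 in the fluoroalcohol oxidizes the trialkoxy ring A of 4 by single-electron transfer to an arene radical cation. A second, neutral molecule of 4 attacks it through its most nucleophilic carbon, and a second electron transfer with loss of two protons (taken up as CF3CO2H) gives the biaryl, so half an equivalent of oxidant suffices. The closest known reaction type is the dehydrogenative (Scholl-type) homocoupling of polyalkoxyarenes by PhI(OCOCF3)2 or FeCl3, a family that includes the C8–C8'' dimerization of per-O-alkylated 5,7-dioxygenated flavones. No ring is closed: the step joins two rings A through C8–C8'. No stereocenter is formed; the new axis arises as a racemate, which the target allows. The selectivity needed is C8 over C6 and C3: C8 is para to the 5-benzyloxy group, ortho to O7 and O1 and meta to the acyl-bearing C4a, whereas C6 gets its para donation only from O1, whose lone pair is shared with the vinylogous ester of ring C, and lies between two benzyloxy groups; C3 is the α-carbon of an electron-poor pyranone, and electrophilic halogenation of 5,7-dialkoxy-benzopyranones picks the same C8. Homodimerization removes the cross-selectivity problem, no ring B is present to compete, and the twisted, more hindered product together with substoichiometric oxidant limits further coupling.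

Step 3
Reactants: 5 5,5',7,7'-tetrakis(benzyloxy)-4H,4'H-[8,8'-bichromene]-4,4'-dione; 6 [4-(benzyloxy)phenyl]boronic acid
Product: 8 5,7-bis(benzyloxy)-2-[4-(benzyloxy)phenyl]-8-[5,7-bis(benzyloxy)-4-oxo-4H-chromen-8-yl]-4H-chromen-4-one, via racemic flavanone–chromone 7 (not isolated)
Conditions: 6 (0.9 equiv), Pd(OCOCF3)2 (10 mol %), 2,2'-bipyridine (12 mol %), AcOH–THF–H2O, 60 °C; then DDQ (1.5 equiv), 1,4-dioxane, 100 °C
Reagents that add atoms: none
Why: A cationic divalent palladium–bipyridine catalyst adds the aryl group of 6 to C2 of one chromone ring (conjugate addition, palladium enolate protonated by water), and DDQ then dehydrogenates C2–C3 of the new flavanone ring to the flavone, so the configuration of 7 is irrelevant. Limiting 6 keeps twofold arylation low, unreacted 5 is recycled, and the untouched chromone ring is inert to DDQ.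

Step 4
Reactants: 8 5,7-bis(benzyloxy)-2-[4-(benzyloxy)phenyl]-8-[5,7-bis(benzyloxy)-4-oxo-4H-chromen-8-yl]-4H-chromen-4-one; 6 [4-(benzyloxy)phenyl]boronic acid
Product: 9 (2S)-5,7-bis(benzyloxy)-2-[4-(benzyloxy)phenyl]-8-{5,7-bis(benzyloxy)-2-[4-(benzyloxy)phenyl]-4-oxo-4H-chromen-8-yl}-2,3-dihydro-4H-chromen-4-one
Conditions: 6 (2 equiv), Pd(OCOCF3)2 (5 mol %), (R)-4-tert-butyl-2-(pyridin-2-yl)-4,5-dihydrooxazole (6 mol %), NH4PF6 (30 mol %), H2O (5 equiv), ClCH2CH2Cl, 50 °C
Reagents that add atoms: none
Why: Catalytic enantioselective conjugate addition of an arylboronic acid to a chromone: the chiral pyridine–oxazoline aryl–palladium complex delivers the aryl group to the Re face of C2 (priorities O1 > C3 > H) and water protonates the palladium enolate, giving 2S; the (R)-ligand is the enantiomer predicted by the facial model for cyclic enones, and its sense is to be confirmed on chromone 4 before use. The flavone ring, a β,β-disubstituted and aryl-conjugated enone, should not react, and both rotamers of 8 should give the (2S) product as a pair of axial diastereomers.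

Step 5
Reactants: 9 (2S)-5,7-bis(benzyloxy)-2-[4-(benzyloxy)phenyl]-8-{5,7-bis(benzyloxy)-2-[4-(benzyloxy)phenyl]-4-oxo-4H-chromen-8-yl}-2,3-dihydro-4H-chromen-4-one
Product: 10 (2S)-5,7-dihydroxy-2-(4-hydroxyphenyl)-8-[5,7-dihydroxy-2-(4-hydroxyphenyl)-4-oxo-4H-chromen-8-yl]-2,3-dihydro-4H-chromen-4-one
Conditions: H2 (1 atm), Pd/C (10 wt %), EtOAc–MeOH, rt
Reagents that add atoms: none
Why: Hydrogenolysis of the six aryl benzyl ethers under neutral conditions releases the phenols without base or Lewis acid, so C2 should keep its configuration; at 1 atm and rt the flavone C2''=C3'' and both ketones are expected to survive if the reaction is stopped once the benzyl ethers are gone.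

## Compound list

1 | 1-[2,4-bis(benzyloxy)-6-hydroxyphenyl]ethan-1-one | CC(=O)c1c(O)cc(OCc2ccccc2)cc1OCc1ccccc1 | starting material
2 | N,N-dimethylformamide dimethyl acetal | COC(OC)N(C)C | starting material
3 | (E)-1-[2,4-bis(benzyloxy)-6-hydroxyphenyl]-3-(dimethylamino)prop-2-en-1-one | CN(C)/C=C/C(=O)c1c(O)cc(OCc2ccccc2)cc1OCc1ccccc1 | intermediate
4 | 5,7-bis(benzyloxy)-4H-chromen-4-one | O=c1ccoc2cc(OCc3ccccc3)cc(OCc3ccccc3)c12 | intermediate
5 | 5,5',7,7'-tetrakis(benzyloxy)-4H,4'H-[8,8'-bichromene]-4,4'-dione (racemic about the axis) | O=c1ccoc2c(-c3c(OCc4ccccc4)cc(OCc4ccccc4)c4c(=O)ccoc34)c(OCc3ccccc3)cc(OCc3ccccc3)c12 | intermediate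
6 | [4-(benzyloxy)phenyl]boronic acid | OB(O)c1ccc(OCc2ccccc2)cc1 | starting material
7 | 5,7-bis(benzyloxy)-2-[4-(benzyloxy)phenyl]-8-[5,7-bis(benzyloxy)-4-oxo-4H-chromen-8-yl]-2,3-dihydro-4H-chromen-4-one (racemic at C2) | O=C1CC(c2ccc(OCc3ccccc3)cc2)Oc2c1c(OCc1ccccc1)cc(OCc1ccccc1)c2-c1c(OCc2ccccc2)cc(OCc2ccccc2)c2c(=O)ccoc12 | intermediate
8 | 5,7-bis(benzyloxy)-2-[4-(benzyloxy)phenyl]-8-[5,7-bis(benzyloxy)-4-oxo-4H-chromen-8-yl]-4H-chromen-4-one | O=c1cc(-c2ccc(OCc3ccccc3)cc2)oc2c(-c3c(OCc4ccccc4)cc(OCc4ccccc4)c4c(=O)ccoc34)c(OCc3ccccc3)cc(OCc3ccccc3)c12 | intermediate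
9 | (2S)-5,7-bis(benzyloxy)-2-[4-(benzyloxy)phenyl]-8-{5,7-bis(benzyloxy)-2-[4-(benzyloxy)phenyl]-4-oxo-4H-chromen-8-yl}-2,3-dihydro-4H-chromen-4-one | O=C1C[C@@H](c2ccc(OCc3ccccc3)cc2)Oc2c1c(OCc1ccccc1)cc(OCc1ccccc1)c2-c1c(OCc2ccccc2)cc(OCc2ccccc2)c2c(=O)cc(-c3ccc(OCc4ccccc4)cc3)oc12 | intermediate
10 | (2S)-5,7-dihydroxy-2-(4-hydroxyphenyl)-8-[5,7-dihydroxy-2-(4-hydroxyphenyl)-4-oxo-4H-chromen-8-yl]-2,3-dihydro-4H-chromen-4-one (CNP0339995.1) | O=C1C[C@@H](c2ccc(O)cc2)Oc2c1c(O)cc(O)c2-c1c(O)cc(O)c2c(=O)cc(-c3ccc(O)cc3)oc12 | target

## Step count and risk

Total step count: 5. Longest linear sequence: 5 steps (1 to 4 to 5 to 8 to 9 to 10).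

**Step 2 (key step).**
- What may go wrong: the oxidation may stall because the basic pyranone carbonyl is hydrogen-bonded or protonated and ring A is thereby deactivated. Site control may be lost through attack at C6 or C3. The product may be oxidized further to oligomers, or benzyl ethers may be cleaved oxidatively.
- Fallback: from 4, electrophilic iodination with I2 and CF3CO2Ag in CH2Cl2 should give 5,7-bis(benzyloxy)-8-iodo-4H-chromen-4-one F1. Reductive Ullmann homocoupling of F1 (activated Cu powder, DMF, 130 °C) comes back to the route at 5.

**Step 3.**
- What may go wrong: arylation of one of two equivalent rings follows statistics at best. Sluggish conjugate addition to the electron-rich chromone would let protodeboronation of 6 consume the limiting reagent, and dehydrogenation by DDQ may be slow on the 5-alkoxy flavanone ring.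
- Fallback: from 5, deprotonative zincation at C2 of one chromone ring with one equivalent of a hindered zinc amide base of the TMPZnCl·LiCl type [(2,2,6,6-tetramethylpiperidin-1-yl)zinc chloride–LiCl] would give the organozinc chloride F2. These bases can be steered between C2 and C3 of chromones by a Lewis-acid additive; the C2-selective regime is used. F2 is not isolated: Negishi coupling with 1-(benzyloxy)-4-iodobenzene under Pd(PPh3)4 in THF comes back to the route at 8 with C2=C3 intact, so no dehydrogenation is needed.

**Step 4.**
- What may go wrong: facial selectivity may be poor for one rotamer of 8 (mismatch between the axis and the catalyst), and turnover may be slow on the hindered, electron-rich chromone ring, which would erode the enantiomeric purity at C2.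
- Fallback: from 5, exhaustive twofold addition of 6 under the step 4 catalyst would give the (2S,2''S)-bis-flavanone F3. Most wrong-face addition ends up in the heterochiral diastereomer, which is removed by chromatography (Horeau principle). Partial dehydrogenation of F3 with DDQ (1 equiv, 1,4-dioxane, 100 °C) then comes back to the route at 9, bypassing 8.

**Step 5.**
- What may go wrong: over-reduction, either by hydrogenolytic opening of the benzylic C2–O1 bond of the flavanone or by saturation of the flavone C2''=C3''; or incomplete debenzylation of the crowded ethers next to the axis.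
- Fallback: from 9, non-reductive debenzylation with BCl3 and pentamethylbenzene as benzyl-cation scavenger (CH2Cl2, −78 °C) gives 10 directly; no new compound is made.

## Further compounds

F1 | step 2 | 5,7-bis(benzyloxy)-8-iodo-4H-chromen-4-one | O=c1ccoc2c(I)c(OCc3ccccc3)cc(OCc3ccccc3)c12
F2 | step 3 | [5,5',7,7'-tetrakis(benzyloxy)-4,4'-dioxo-4H,4'H-8,8'-bichromen-2-yl]zinc chloride | Cl[Zn]c1cc(=O)c2c(OCc3ccccc3)cc(OCc3ccccc3)c(-c3c(OCc4ccccc4)cc(OCc4ccccc4)c4c(=O)ccoc34)c2o1
F3 | step 4 | (2S,2'S)-5,5',7,7'-tetrakis(benzyloxy)-2,2'-bis[4-(benzyloxy)phenyl]-2,2',3,3'-tetrahydro-4H,4'H-[8,8'-bichromene]-4,4'-dione | O=C1C[C@@H](c2ccc(OCc3ccccc3)cc2)Oc2c1c(OCc1ccccc1)cc(OCc1ccccc1)c2-c1c(OCc2ccccc2)cc(OCc2ccccc2)c2c1O[C@H](c1ccc(OCc3ccccc3)cc1)CC2=O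
F0 | step 5 | none | none
A1 | alternative 1 | 5,7-bis(benzyloxy)-2-[4-(benzyloxy)phenyl]-8-iodo-4H-chromen-4-one | O=c1cc(-c2ccc(OCc3ccccc3)cc2)oc2c(I)c(OCc3ccccc3)cc(OCc3ccccc3)c12
A2 | alternative 1 | (2S)-5,7-bis(benzyloxy)-2-[4-(benzyloxy)phenyl]-8-(4,4,5,5-tetramethyl-1,3,2-dioxaborolan-2-yl)-2,3-dihydro-4H-chromen-4-one | O=C1C[C@@H](c2ccc(OCc3ccccc3)cc2)Oc2c1c(OCc1ccccc1)cc(OCc1ccccc1)c2B1OC(C)(C)C(C)(C)O1
A3 | alternative 2 | (2S)-5,7-bis(benzyloxy)-2-[4-(benzyloxy)phenyl]-2,3-dihydro-4H-chromen-4-one | O=C1C[C@@H](c2ccc(OCc3ccccc3)cc2)Oc2cc(OCc3ccccc3)cc(OCc3ccccc3)c12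
A4 | alternative 2 | 5,7-bis(benzyloxy)-2-[4-(benzyloxy)phenyl]-4H-chromen-4-one | O=c1cc(-c2ccc(OCc3ccccc3)cc2)oc2cc(OCc3ccccc3)cc(OCc3ccccc3)c12
A5 | alternative 3 | 5,5',7,7'-tetrakis(benzyloxy)-2,2'-bis[4-(benzyloxy)phenyl]-4H,4'H-[8,8'-bichromene]-4,4'-dione | O=c1cc(-c2ccc(OCc3ccccc3)cc2)oc2c(-c3c(OCc4ccccc4)cc(OCc4ccccc4)c4c(=O)cc(-c5ccc(OCc6ccccc6)cc5)oc34)c(OCc3ccccc3)cc(OCc3ccccc3)c12
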